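**Plan**
- **Retrosynthesis.** The C6–allyl bond is cut first: a carboxyl takes its place and is tied to the benzylic oxygen as a γ-butyrolactone. Then C2=C3 and C5–C6 of the cyclohexenone are cut together, leaving a 3-(ylide-acyl) lactone and 2-methoxyacrolein. The acyl–lactone bond and the lactone lead back to a syn crotylation of 3,4,5-trimethoxybenzaldehyde.
- **Enabling feature.** The ring carbonyl C1 is flanked by C2 and C6. These form a 1,3-bis-nucleophile once C2 is a keto-stabilised phosphorus ylide and C6 is the α-carbon of a β-keto lactone. C3–C4(OMe)–C5 is the skeleton of a 2-alkoxy enal (aldehyde carbon C3, Michael terminus C5). The benzylic oxygen stands γ to C6, so a carboxyl on C6 closes a five-membered ring that is not in the target.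
- **Forward order.** Side chain, temporary lactone ring, acyl ylide, six-membered ring by [3+3] Michael–Wittig annulation, then lactone opening with loss of CO2 and entry of the allyl group.
- **Stereochemistry.** The carbinol and methyl carbons come from a catalytic asymmetric Z-crotylboration. The cis methyl/aryl face of the lactone fixes the spiro carbon, which relays to C4–OMe during ring closure. C6 is set last by decarboxylative allylation anti to OMe, matched with the A(1,3) bias of the side chain and with the (S)-PHOX ligand.

Key step: step 7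

Assumption: (R)-TRIP is taken to direct the boronate to the Re face of the aryl aldehyde, as with benzaldehyde; if the sense were opposite, its enantiomer would be used.

Step 1
Reactants: 1 3,4,5-trimethoxybenzaldehyde; 2 (Z)-crotylboronic acid pinacol ester
Product: 4 (1R,2S)-2-methyl-1-(3,4,5-trimethoxyphenyl)but-3-en-1-ol, via pinacol borate ester 3 (not isolated)
Conditions: (R)-TRIP (5 mol %), 4 Å MS, toluene, −30 °C; aqueous work-up
Reagents that add atoms: none
Why: Chiral-phosphoric-acid-catalysed crotylboration runs through a closed Zimmerman–Traxler chair, in which the Z-boronate gives the syn relationship and the catalyst selects the Re face of the aldehyde, which should set (1R,2S).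

Step 2
Reactants: 4 (1R,2S)-2-methyl-1-(3,4,5-trimethoxyphenyl)but-3-en-1-ol
Product: 6 (1R,2S)-2-methyl-1-(3,4,5-trimethoxyphenyl)butane-1,4-diol, via bis-borane adduct 5 (not isolated)
Conditions: 9-BBN-H (2.5 equiv), THF, 0 °C to rt; then 3 M aq. NaOH, 30% H2O2, 0 °C to rt
Reagents that add atoms: 9-BBN-H, B1C2CCCC1CCC2 (stays only in 5); hydrogen peroxide, OO
Why: Anti-Markovnikov hydroboration–oxidation of the monosubstituted alkene with the bulky borane puts the hydroxyl on the terminal carbon and touches no stereocenter.

Step 3
Reactants: 6 (1R,2S)-2-methyl-1-(3,4,5-trimethoxyphenyl)butane-1,4-diol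
Product: 8 (4S,5R)-4-methyl-5-(3,4,5-trimethoxyphenyl)dihydrofuran-2(3H)-one (methyl and aryl cis), via lactol 7 (not isolated)
Conditions: TEMPO (10 mol %), PhI(OAc)2 (2.5 equiv), CH2Cl2, rt
Reagents that add atoms: none
Why: In this TEMPO-mediated oxidative lactonisation the primary alcohol is oxidised faster than the hindered secondary one, the aldehyde closes to the lactol, and the lactol is oxidised on to the lactone, which holds methyl and aryl on one face of a five-membered ring.

Step 4
Reactants: 8 (4S,5R)-4-methyl-5-(3,4,5-trimethoxyphenyl)dihydrofuran-2(3H)-one; 9 2-chloro-N-methoxy-N-methylacetamide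
Product: 11 (4S,5R)-3-(chloroacetyl)-4-methyl-5-(3,4,5-trimethoxyphenyl)dihydrofuran-2(3H)-one (C3 labile), via lithium enolate 10 (not isolated)
Conditions: LiHMDS (2.1 equiv), THF, −78 °C; 9, −78 to −40 °C; AcOH quench
Reagents that add atoms: LiHMDS, [Li+].C[Si](C)(C)[N-][Si](C)(C)C (lithium stays only in 10)
Why: This is a crossed Claisen-type C-acylation of a lactone enolate with a Weinreb amide, whose chelated tetrahedral adduct should last until the quench and so shield the C–Cl bond; the new C3 center equilibrates and is of no consequence.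

Step 5
Reactants: 11 (4S,5R)-3-(chloroacetyl)-4-methyl-5-(3,4,5-trimethoxyphenyl)dihydrofuran-2(3H)-one
Product: 13 (4S,5R)-4-methyl-3-[(triphenyl-λ5-phosphanylidene)acetyl]-5-(3,4,5-trimethoxyphenyl)dihydrofuran-2(3H)-one, via phosphonium chloride 12 (not isolated)
Conditions: PPh3, toluene, 70 °C; then aq. Na2CO3, CH2Cl2, rt
Reagents that add atoms: triphenylphosphine, c1ccc(cc1)P(c1ccccc1)c1ccccc1
Why: SN2 quaternisation of PPh3 by the α-chloro ketone followed by deprotonation of the P–CH2–C=O position gives the keto-stabilised Wittig ylide, the same sequence used on 4-chloroacetoacetates.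

Step 6
Reactants: 14 1,1,2-trimethoxyethane
Product: 16 2-methoxyacrolein (2-methoxyprop-2-enal), via methoxyacetaldehyde 15 (not isolated)
Conditions: Amberlyst-15, H2O, 50 °C, filter; then 37% aq. HCHO, pyrrolidine (10 mol %), propionic acid (10 mol %), i-PrOH, 45 °C; distil
Reagents that add atoms: water, O; formaldehyde, C=O
Why: Acetal hydrolysis is followed by amine/acid-catalysed α-methylenation of the aldehyde (Mannich condensation and elimination), a standard entry to 2-substituted acroleins.

Step 7
Reactants: 13 (4S,5R)-4-methyl-3-[(triphenyl-λ5-phosphanylidene)acetyl]-5-(3,4,5-trimethoxyphenyl)dihydrofuran-2(3H)-one; 16 2-methoxyacrolein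
Product: 18 (3R,4S,5S,9R)-9-methoxy-4-methyl-3-(3,4,5-trimethoxyphenyl)-2-oxaspiro[4.5]dec-7-ene-1,6-dione, via Michael adduct aldehyde 17 (not isolated)
Conditions: 16 (1.5 equiv), DABCO (30 mol %), LiClO4 (30 mol %), CHCl3, 0 to 35 °C
Reagents that add atoms: none
Why: Proposed new method: Li+/DABCO soft enolisation of the doubly activated C3–H of 13 starts a conjugate addition to the CH2 terminus of 16, the aldehyde enolate is protonated to 17, and the keto-stabilised ylide carbon then attacks the new saturated aldehyde and expels Ph3PO (intramolecular Wittig reaction), so that C5–C6 and C2=C3 (target numbering) arise in one operation. The closest known reaction type is the tandem Michael–Wittig [3+3] cyclohexenone annulation of 4-(triphenylphosphoranylidene)acetoacetates with enals, shown for CH2 donors and 3-substituted enals but not for a tertiary donor or a 2-alkoxyacrolein. The only ring closed is the carbocycle, by a 6-(enolendo)-exo-trig attack of the ylide carbon on the aldehyde, and the ring size enforces the cis alkene. The spiro carbon is controlled by the temporary lactone, whose methyl and aryl groups stand on the same face of the planar enolate, so that 16 adds to the opposite face. The methoxy carbon is set under Curtin–Hammett control, because the epimers of 17 interconvert by enolisation and by retro-Michael/Michael addition while only the Wittig step is irreversible, and the chair-like closure with OMe equatorial (anti to the incoming ylide carbon as in the polar Felkin–Anh model) and the methyl-bearing lactone carbon equatorial should be the fastest, which places OMe cis to that carbon (9R). The step needs 1,4-addition at C3 of the lactone before any olefination of free 16, which the substrate secures because the keto ylide reacts only slowly with a conjugated, donor-substituted aldehyde at this temperature, whereas the β-keto lactone C–H is the most acidic site and, after the addition, the reactive saturated aldehyde sits within reach of the ylide.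

Step 8
Reactants: 18 (3R,4S,5S,9R)-9-methoxy-4-methyl-3-(3,4,5-trimethoxyphenyl)-2-oxaspiro[4.5]dec-7-ene-1,6-dione; 19 allyl acetate
Product: 22 megaphone [(4R,6R)-6-[(1R,2S)-1-hydroxy-1-(3,4,5-trimethoxyphenyl)propan-2-yl]-4-methoxy-6-(prop-2-en-1-yl)cyclohex-2-en-1-one], via potassium carboxylate 20 (not isolated), via silyl ether 21 (not isolated)
Conditions: KOSiMe3 (1.05 equiv), THF, 0 °C to rt; then 19, Pd2(dba)3 (2.5 mol %), (S)-t-Bu-PHOX (6.25 mol %), THF–toluene, 30 °C; then 10% aq. citric acid, MeOH, rt
Reagents that add atoms: potassium trimethylsilanolate, C[Si](C)(C)[O-].[K+] (stays only in 20 and 21)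
Why: Silanolate cleavage of the lactone acyl–oxygen bond gives the anhydrous β-keto carboxylate with the carbinol masked as its silyl ether, zerovalent palladium ionises allyl acetate, loss of CO2 gives the site-specific enolate, and the Tsuji-type decarboxylative asymmetric allylic alkylation should form C6 on the face anti to the C4 methoxy group, which is also the face favoured by A(1,3) strain in the side chain (its methyl, not the aryl carbinol, lies there) and by the (S)-ligand, after which mild acid removes the silyl ether.

**Compound list**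
1 | 3,4,5-trimethoxybenzaldehyde | O=Cc1cc(OC)c(OC)c(OC)c1 | starting material
2 | (Z)-crotylboronic acid pinacol ester | C/C=C\CB1OC(C)(C)C(C)(C)O1 | starting material
3 | pinacol borate ester of 4 | C=C[C@H](C)[C@@H](OB1OC(C)(C)C(C)(C)O1)c1cc(OC)c(OC)c(OC)c1 | intermediate
4 | (1R,2S)-2-methyl-1-(3,4,5-trimethoxyphenyl)but-3-en-1-ol | C=C[C@H](C)[C@@H](O)c1cc(OC)c(OC)c(OC)c1 | intermediate
5 | bis-borane adduct (C4-alkyl and O-borinate of 9-BBN) | C(CB1C2CCCC1CCC2)[C@H](C)[C@@H](OB1C2CCCC1CCC2)c1cc(OC)c(OC)c(OC)c1 | intermediate
6 | (1R,2S)-2-methyl-1-(3,4,5-trimethoxyphenyl)butane-1,4-diol | OCC[C@H](C)[C@@H](O)c1cc(OC)c(OC)c(OC)c1 | intermediate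
7 | (4S,5R)-4-methyl-5-(3,4,5-trimethoxyphenyl)tetrahydrofuran-2-ol (anomers) | OC1C[C@H](C)[C@H](c2cc(OC)c(OC)c(OC)c2)O1 | intermediate
8 | (4S,5R)-4-methyl-5-(3,4,5-trimethoxyphenyl)dihydrofuran-2(3H)-one | O=C1C[C@H](C)[C@H](c2cc(OC)c(OC)c(OC)c2)O1 | intermediate
9 | 2-chloro-N-methoxy-N-methylacetamide | ClCC(=O)N(C)OC | starting material
10 | lithium enolate of 8 | [Li+].[O-]C1=C[C@H](C)[C@H](c2cc(OC)c(OC)c(OC)c2)O1 | intermediate
11 | (4S,5R)-3-(chloroacetyl)-4-methyl-5-(3,4,5-trimethoxyphenyl)dihydrofuran-2(3H)-one (C3 labile) | O=C1C(C(=O)CCl)[C@H](C)[C@H](c2cc(OC)c(OC)c(OC)c2)O1 | intermediate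
12 | [2-[(4S,5R)-4-methyl-2-oxo-5-(3,4,5-trimethoxyphenyl)tetrahydrofuran-3-yl]-2-oxoethyl]triphenylphosphonium chloride | O=C1C(C(=O)C[P+](c2ccccc2)(c2ccccc2)c2ccccc2)[C@H](C)[C@H](c2cc(OC)c(OC)c(OC)c2)O1.[Cl-] | intermediate
13 | (4S,5R)-4-methyl-3-[(triphenyl-λ5-phosphanylidene)acetyl]-5-(3,4,5-trimethoxyphenyl)dihydrofuran-2(3H)-one (C3 labile) | O=C1C(C(=O)C=P(c2ccccc2)(c2ccccc2)c2ccccc2)[C@H](C)[C@H](c2cc(OC)c(OC)c(OC)c2)O1 | intermediate
14 | 1,1,2-trimethoxyethane | COCC(OC)OC | starting material
15 | methoxyacetaldehyde | COCC=O | intermediate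
16 | 2-methoxyacrolein | C=C(OC)C=O | intermediate
17 | 2-methoxy-3-[(3S,4S,5R)-4-methyl-2-oxo-3-[(triphenyl-λ5-phosphanylidene)acetyl]-5-(3,4,5-trimethoxyphenyl)tetrahydrofuran-3-yl]propanal (equilibrating at the methoxy carbon) | O=C1[C@](C(=O)C=P(c2ccccc2)(c2ccccc2)c2ccccc2)([C@H](C)[C@H](c2cc(OC)c(OC)c(OC)c2)O1)CC(OC)C=O | intermediate
18 | (3R,4S,5S,9R)-9-methoxy-4-methyl-3-(3,4,5-trimethoxyphenyl)-2-oxaspiro[4.5]dec-7-ene-1,6-dione | O=C2[C@]1([C@H](C)[C@H](c3cc(OC)c(OC)c(OC)c3)O2)C[C@@H](OC)C=CC1=O | intermediate
19 | allyl acetate | C=CCOC(C)=O | starting material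
20 | potassium (1S,5R)-5-methoxy-2-oxo-1-[(1R,2S)-1-(3,4,5-trimethoxyphenyl)-1-(trimethylsilyloxy)propan-2-yl]cyclohex-3-ene-1-carboxylate | [K+].[O-]C(=O)[C@]1([C@H](C)[C@@H](O[Si](C)(C)C)c2cc(OC)c(OC)c(OC)c2)C[C@@H](OC)C=CC1=O | intermediate
21 | megaphone trimethylsilyl ether | C=CC[C@]1([C@H](C)[C@@H](O[Si](C)(C)C)c2cc(OC)c(OC)c(OC)c2)C[C@@H](OC)C=CC1=O | intermediate
22 | megaphone | C=CC[C@]1([C@H](C)[C@@H](O)c2cc(OC)c(OC)c(OC)c2)C[C@@H](OC)C=CC1=O | target

Total step count: 8. Longest linear sequence: 7 (steps 1 to 5, 7 and 8).

**Steps most likely to fail**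

**Step 7.**
- What may go wrong: conjugate addition to the captodative enal may be slow, so that intermolecular olefination of the free aldehyde or polymerisation of the enal takes over. Ring closure may also outrun the equilibration of the aldehyde epimers, which would erode selectivity at the methoxy carbon.
- Fallback (known chemistry, oxygen introduced after ring formation), from 13 back to 18: 13 is combined with acrolein under amine-base catalysis. Michael addition of 2-acyl lactones to acrolein and the intramolecular Wittig closure then give the des-methoxy spiro enone F1.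
- TBSOTf/Et3N converts it into the linear silyl dienol ether F2; only γ-deprotonation is possible because the α′ carbon is quaternary.
- Dimethyldioxirane in a vinylogous Rubottom oxidation should attack the face opposite the pseudoaxial lactone carbonyl and give the γ-hydroxy enone F3.
- MeOTf with 2,6-di-tert-butyl-4-methylpyridine methylates F3 to 18.

**Step 8.**
- What may go wrong: the silanolate may attack the ketone and cause retro-Claisen ring cleavage. The palladium enolate may be protonated instead of allylated. Facial selectivity at the crowded enolate carbon may be poor.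
- Fallback (lithium enolate alkylation in place of palladium catalysis), from 18 back to 22: Me3SnOH in 1,2-dichloroethane at 80 °C hydrolyses the lactone, and the β-keto acid decarboxylates on heating to the hydroxy enone F4.
- Kinetic double deprotonation (LDA, 2.2 equiv, THF, −78 °C) gives the alkoxide/cross-conjugated enolate. Allyl iodide should alkylate it at carbon, anti to the methoxy group and on the face left open by the side chain, to give 22.

**Step 4.**
- What may go wrong: chloride may be lost by displacement or epoxide closure in the tetrahedral adduct. Proton transfer between product and enolate may also stop the acylation.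
- Fallback (aldol condensation in place of the Wittig closure, so that neither halide nor phosphorus is needed), from 8 back to 18: the enolate of 8 is acetylated with N-acetylimidazole to the acetyl lactone F5.
- Base-catalysed Michael addition to 16, anti to methyl and aryl, gives the keto aldehyde F6.
- Piperidinium acetate in warm toluene closes the methyl ketone onto the aldehyde and dehydrates the aldol to 18. This is the established Michael/aldol-condensation [3+3] route from acetoacetate-type donors and enals.

**Further compounds**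
F1 | step 7 | (3R,4S,5S)-4-methyl-3-(3,4,5-trimethoxyphenyl)-2-oxaspiro[4.5]dec-7-ene-1,6-dione | O=C2[C@]1([C@H](C)[C@H](c3cc(OC)c(OC)c(OC)c3)O2)CCC=CC1=O
F2 | step 7 | (3R,4S,5S)-6-(tert-butyldimethylsilyloxy)-4-methyl-3-(3,4,5-trimethoxyphenyl)-2-oxaspiro[4.5]deca-6,8-dien-1-one | O=C2[C@]1([C@H](C)[C@H](c3cc(OC)c(OC)c(OC)c3)O2)CC=CC=C1O[Si](C)(C)C(C)(C)C
F3 | step 7 | (3R,4S,5S,9R)-9-hydroxy-4-methyl-3-(3,4,5-trimethoxyphenyl)-2-oxaspiro[4.5]dec-7-ene-1,6-dione | O=C2[C@]1([C@H](C)[C@H](c3cc(OC)c(OC)c(OC)c3)O2)C[C@@H](O)C=CC1=O
F4 | step 8 | (4R)-6-[(1R,2S)-1-hydroxy-1-(3,4,5-trimethoxyphenyl)propan-2-yl]-4-methoxycyclohex-2-en-1-one (C6 epimers) | O=C1C=C[C@H](OC)CC1[C@H](C)[C@@H](O)c1cc(OC)c(OC)c(OC)c1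
F5 | step 4 | (4S,5R)-3-acetyl-4-methyl-5-(3,4,5-trimethoxyphenyl)dihydrofuran-2(3H)-one (C3 labile) | O=C1C(C(C)=O)[C@H](C)[C@H](c2cc(OC)c(OC)c(OC)c2)O1
F6 | step 4 | 3-[(3S,4S,5R)-3-acetyl-4-methyl-2-oxo-5-(3,4,5-trimethoxyphenyl)tetrahydrofuran-3-yl]-2-methoxypropanal | O=C1[C@](C(C)=O)([C@H](C)[C@H](c2cc(OC)c(OC)c(OC)c2)O1)CC(OC)C=O
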